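Take the last stretch of the gamma run, not its end point, and divide by the catalyst: that was how I answered your request for a quick number on this flask.

| flask | solid substrate | gas phase | catalyst | remark | time |
|---|---|---|---|---|---|
| beta | 33 mM | 1.4 mM (held) | 1.4 mM (in portions, 2) | the very flask that is asked about, followed so far; portions every 15 min |  |
| gamma | 33 mM | 1.4 mM (held) | 0.70 mM (in portions, 2) | run made earlier; portions every 15 min |  |
| flask | 33 mM | 1.4 mM (held) | 1.4 mM (in portions, 2) | the portions of catalyst follow each other after 15 min, the first at the start | 1.0 h |

- beta (time / min: target / %): 1.00: 0; 2.00: 0.6; 3.00: 0; 4.00: 0; 5.00: 0.8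
- gamma (time / min: target / %): 12.0: 0.2; 25.0: 1.5; 40.0: 5.4; 50.0: 6.7; 60.0: 8.8

(readings scatter by 0.5 percentage points)

- given per volume of solution although it is solid: solid substrate
- at the start none of the gas is dissolved
- steps that have been proposed: gas phase <-> dissolved gas; starting material + dissolved gas + catalyst -> catalyst + target; dissolved gas -> decomposed reagent; solid substrate <-> starting material
- at the start none of the solid substrate is in solution

- amount of target in percent of the solid substrate charged, at 6.0 min, 20 min and 1.0 h

From 40.0 min to 60.0 min gamma's target rose 3.4 percentage points, with each reading good to 0.5 points. I froze what stood in solution over that stretch, the dissolved gas and the starting material, and kept one number: the turnover frequency T, the target made per minute per catalyst charged, which gamma's readings put at 0.0801 min⁻¹.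

The flask holds twice gamma's catalyst, the whole charge being in from the second portion at 15 min. So I multiplied T by the charge and by the 45.0 min from that portion to 1.0 h, divided by the solid charged, set aside what the first portion had made, and got 15.3 %. The same product gave 1.70 % at 20 min. For 6.0 min I named no figure above the scatter of the beta readings, 0.5 points.

Your forecast gave 0.2 %, 1.6 % and 15 % at those times, by doubling gamma and then, in your words, “I shade the 1 h value down”. My route used a slope and a time instead of gamma's end reading, and it needed no shading.

The flask gave 0.280 %, 2.70 % and 14.9 %, so your forecast stands within its margin.

    gas phase ⇌ dissolved gas, rate k1*(csat - [dissolved gas]) (kL = 1.90 min⁻¹)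
    starting material + dissolved gas + catalyst → catalyst + target (k = 2700 L² mol⁻² min⁻¹)
    dissolved gas → decomposed reagent (k = 0.0150 min⁻¹)
    solid substrate ⇌ starting material, rate k4*(cs4 - [starting material]) while solid is left; crystals form when [starting material] > cs4 (solubility = 21.0 mM, k = 0.120 min⁻¹)

At 0.500 h and at 1.00 h the flask held dissolved gas at 1.34 mM and 1.34 mM, and starting material at 59.7 % and 61.0 %. Starting from the flask's 5.65 % of target at 0.500 h, T carries the target to 15.9 % at 1.0 h, and the flask stood at 14.9 %.

All runs are simulated with constants of no real substance, and the scatter is random.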